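At the last reading, 40.0 min in the dusk run and 40.0 min in the noon run, the fraction f of the starting material left stands at 71.2% and 60.2%. We freeze each curve as the loss of a steady share per minute, an apparent first-order constant.

| flask | starting material | reagent | free catalyst | remark |
|---|---|---|---|---|
| dusk | 0.54 M | 1.1 equiv | 0.2 mol% | run made earlier |
| noon | 1.2 M | 1.1 equiv | 0.2 mol% | run made earlier |
| spring | 0.80 M | 1.1 equiv | 0.1 mol% | run made earlier |
| flask | 0.80 M | 1.10 equiv | 0.2 mol% |  |

| run | time / min | product / % | starting material / % |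
|---|---|---|---|
| dusk | 3.00 | 3.0 | 97.2 |
| dusk | 4.00 | 4.7 | 96.2 |
| dusk | 6.00 | 5.2 | 94.0 |
| dusk | 10.0 | 7.1 | 90.6 |
| dusk | 15.0 | 13.6 | 87.8 |
| dusk | 25.0 | 19.7 | 80.0 |
| dusk | 40.0 | 27.5 | 71.2 |
| noon | 2.00 | 2.8 | 97.0 |
| noon | 6.00 | 9.2 | 90.6 |
| noon | 10.0 | 13.1 | 87.9 |
| noon | 15.0 | 18.6 | 80.2 |
| noon | 20.0 | 22.3 | 75.7 |
| noon | 30.0 | 34.2 | 69.3 |
| noon | 40.0 | 37.1 | 60.2 |
| spring | 8.00 | 3.9 | 95.2 |
| spring | 15.0 | 10.4 | 91.3 |
| spring | 20.0 | 10.6 | 88.6 |
| spring | 30.0 | 14.9 | 84.3 |
| spring | 40.0 | 19.6 | 82.1 |

(each reading ± 1 percentage point)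

1. apparent order in reagent when 20% of the starting material are converted (percent change of the rate of making product for one percent more reagent charged)
2. factor on the rate of making product when 20% of the starting material are converted if reagent is charged twice over



k = −ln f / t, so dusk gives 0.00849 min⁻¹ and noon 0.0127 min⁻¹

Reagent and catalyst are charged in proportion to the starting material, so a stronger charge raises all three together, and k grows with the concentration to the power a + b + c minus one, where a, b and c are the orders in starting material, reagent and catalyst. The reagent charge can't separate them, because dusk, noon and spring share 1.1 equiv. Two readings matter: one point on dusk moves the exponent by 0.0525, while one point on spring moves c by 0.0914, which is more.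

exponent = ln(k noon / k dusk) / ln(1.2 M / 0.54 M) = 0.503

At 0.80 M this gives 0.0103 min⁻¹. Spring's 0.00493 min⁻¹ at 0.1 mol% then reads c as 1.07, which is one within that scatter. So the exponent is the shared order, a + b, the order that starting material and reagent divide between them. Split evenly, we commit to 0.251 in reagent and a factor of 1.19.

The forecast says 0.6 and 1.5, dividing a combined 1.5: “Splitting it fairly evenly, with a slight allowance for saturation in reagent”.

The flask gives 0.37 and 1.20.

    catalyst intermediate B ⇌ catalyst intermediate C (K = 0.430, k = 0.400 s⁻¹)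
    reagent + catalyst intermediate A → spent catalyst (k = 0.00110 M⁻¹ s⁻¹)
    starting material + free catalyst ⇌ catalyst intermediate A (K = 3.10 M⁻¹, k = 0.700 M⁻¹ s⁻¹)
    reagent + catalyst intermediate A → catalyst intermediate B (k = 0.640 M⁻¹ s⁻¹)
    catalyst intermediate C ⇌ free catalyst + product (K = 1.30 M, k = 1.20 s⁻¹)

At 0.500 h catalyst intermediate B, the resting state, holds 33.3% of the catalyst in the flask, more than any other working form. Carried to 0.80 M by the exponent 0.503, the frozen constant leaves 53.7% in the flask at 1.00 h, where 56% stands. Scaled to spring's loading, it leaves 85.6% at 30.0 min, where the spring run reads 84.3%.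

The earlier runs and the new flask are simulated on assumed constants; the scatter is artificial.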